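## Structural features

The target is a (2R)-flavanone: phenyl ring B sits on C2 of the pyranone ring C, which is fused through C4a–C8a to ring A. Ring A is a hexasubstituted phloroglucinol with free phenols at C5 and C7, the ring C ether oxygen O1 at C8a, a methyl group at C6, the ketone carbon on C4a and a methine carbon on C8. That methine (S) carries hydrogen, an isobutyl group, C8 of ring A and C2' of ring D, the enolised 3-hydroxy-4,4,6,6-tetramethylcyclohex-2-ene-1,5-dione (a syncarpic acid unit). The two stereocentres are 1,5-related through C2–O1–C8a–C8–CH and too far apart to steer one another, so each needs its own source of asymmetry. Three features are fragile: C2 is a benzylic ether β to the C4 ketone and is lost through the chalcone whenever C3 is enolised or O1–C2 ionises; the methine lies between an electron-rich arene and an acidic 1,3-dicarbonyl, so a free ortho phenol can expel ring D by retro-Michael cleavage through an ortho-quinone methide, and strong acid can dealkylate C8; ring D is as acidic as a carboxylic acid, chelates metals and can condense with a neighbouring phenol to a pyran. The real difficulty is ring A: no carbon is free, its three oxygens have different fates, and the C8 methine cannot be introduced with stereocontrol on a finished arene. The key step uses the fact that C8a, C8, the methine with its isobutyl group and the CH2 that becomes C2' are the carbon chain of 3-isobutylglutaric acid. C8a is a carboxyl carbon and C8 its α-carbon, so ring A can be grown around a centre fixed by desymmetrising the anhydride, and the carboxyl oxygen emerges as the one free phenol, C8a–OH.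

## Logic of the disconnections

**23 ⇒ 22.** The two O–ethyl bonds at C5 and C7 are cut last. The C5 oxygen must stay blocked until ring C exists, so that only the C8a oxygen can become O1. A free C7–OH next to the methine would open the retro-Michael path during the basic steps. Ethyl is kept because 4 and 7 are the commercial ynol ethers that survive the benzannulation; benzyl or tert-butyl ynol ethers rearrange or fragment below that temperature. The demand is a dealkylation that neither enolises C3 nor ionises O1–C2, which is why a soft-nucleophile, low-temperature Lewis acid method is used and not a hot or protic one.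

**22 ⇒ 20 + 21.** The C2–aryl bond is cut. Closing ring C by oxa-Michael addition would make the same centre through a reversible C–O bond formation, under base, with ring D present as an acid. Cutting the C–C bond moves the asymmetric event to a catalyst-controlled conjugate arylation of a flat chromone. The gain is that 20 has no ring C stereocentre and 21 is commercial. The demand is a catalyst that tolerates the acidic, chelating ring D and an electron-rich chromone, and a medium too weakly basic to reopen the product.

**20 ⇒ 18 ⇒ 17.** O1–C2 and C2–C3 are cut (C2 comes from a one-carbon formyl donor), then C4–C4a (an acetyl group). C4a is the only unsubstituted carbon of ring A and C8a–OH the only free phenol, so acylation and closure have one possible outcome each. The gain is 17, which has no ring C at all. The demand is an acylation mild enough to spare the C5 ether next to the new ketone, and a formylation that tolerates ring D as its enolate.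

**17 ⇒ 13 + 15.** Ring D is cut at C1'–C6' and C2'–C3', and the C8a–O acyl bond is restored. The CH2–C(=O) arm of the glutarate is C2'–C1'; the other four ring carbons with both gem-dimethyl groups are available in 15. Lactone 13 serves twice: as an aryl ester it is an activated acyl donor, and it masks C8a–OH until ring D is in place. The polarity is chosen so that the nucleophile is the single enolate 15 can form and the last bond is closed by the enolate next to the methine. The reverse union (enolate of 13 onto 14) would leave a doubly activated C–H that quenches the enolate needed for ring closure. The demand is that acylation outruns proton transfer and that the Dieckmann closure onto a hindered ester goes to completion.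

**15 ⇒ 14.** One C(=O)–CMe2 bond of the four-membered ring and an O–CH3 bond are cut; this is the ring opening of a strained, non-enolisable dione by an alkoxide. The gain is a commercial starting material. The demand is small.

**13 ⇒ 12.** The lactone C–O bond is cut. The gain is the phenol ester that the benzannulation delivers directly. The demand is only that C8a–OH be the sole phenol, which the key step guarantees.

**12 ⇒ 6 + 7.** Ring A is cut at C4a–C8a and C5–C6 into a four-carbon cyclobutenone and a two-carbon ynol ether. This is the only cut that lets the arene be built around a stereocentre made beforehand, and it differentiates the three oxygens by origin (ketene oxygen free, two ynol ether oxygens alkylated). The gain is one ring, two skeletal bonds and full substitution in one operation. The demand is that a 3-alkoxycyclobutenone opens to its vinylketene under conditions that 7 survives, and that the side-chain C–H stays out of hydrogen shifts.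

**6 ⇒ 3 + 4 (through 5).** The cyclobutenone is cut at C(=O)–C(CH3) and C(OEt)–CH, the retron of a ketene–ynol ether [2+2] cycloaddition; the ketene carbon is the former carboxyl carbon. The gain is an acyclic acid chloride and a commercial alkyne. The demand is slow generation of an aldoketene and an acid chloride that does not exchange its two arms.

**3 ⇒ 2 ⇒ 1.** The C–Cl bond and then one ester C–O bond are cut, back to the meso anhydride. The gain is that the methine configuration comes from a catalytic desymmetrisation of a commodity compound. The demand is high enantiotopic group selectivity, with enrichment by salt crystallisation if needed.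

## Other disconnections considered

**Alternative 1:** The cut removes the four C–CH3 bonds of ring D (and the C7 O–CH3 bond), tracing ring D back to a trihydroxyphenyl ring in precursor A2. In the forward step a methyl halide and an alkoxide base would methylate the two unsubstituted ring carbons of A2 twice each and give A1.
- In its favour: one operation builds both quaternary carbons; dearomative tetramethylation of phloroglucinols is the classical entry to this ring; the flavone has no C2 centre for the strong base to scramble.
- Against it here: in the classical cases the third ring carbon carries a deactivating acyl group, whereas in A2 it carries an alkyl group and is as nucleophilic as the others, so a fifth C-methylation and O-methylation should compete. The methine of A2 is a bis-benzylic centre between two phloroglucinol rings with free ortho phenols, hard to obtain as one enantiomer and open to ortho-quinone methide scrambling under the alkoxide conditions. After A1, the C2=C3 bond must still be reduced enantioselectively and two methyl ethers removed.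
- Comparison: on ring D step economy the alternative is the better plan (one step against steps 6 and 7). On the final ether cleavage the two are equal. On mechanism it relies on a delicate balance of enolate reactivities, where the chosen plan relies on a pericyclic cascade whose regiochemistry follows from polarity. On structure it is weaker, because it leaves the source of both stereocentres open.

**Alternative 2:** The cut removes C8a–O1, C4–C4a and O1–C2. The aryne from silyl triflate A4 would insert into the carboxyl C–O bond of acid A5, and the resulting phenoxide would add to the ynone to close ring C as flavone A3.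
- In its favour: the bicyclic core with the right oxygen pattern forms in one step; the methoxy group next to the aryne directs the nucleophile to the distal carbon (C8a); the step is convergent.
- Against it here: A4 is a pentasubstituted arene that needs its own multistep preparation. A3 is achiral and contains none of the difficult parts: C8 still bears hydrogen and must be alkylated on a ring whose activating oxygens are methylated, with no handle for the methine configuration. Ring D, the asymmetric reduction of C2=C3 and the ether cleavage remain.
- Comparison: to rings A and C it is faster and more convergent than the chosen plan, and is the better plan on that point. On the protecting-group endgame the two are equal. Mechanistically a polar insertion cascade and an electrocyclic cascade are both credible. On structure the alternative solves the easy half, whereas step 4 of the chosen plan carries the methine through and sets up the direction of ring C closure.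

**Alternative 3:** The cut removes C4–C4a. Aryl ether acid A7, with C2 taken from the chiral pool, would be activated as a mixed anhydride or in a strongly dehydrating acid and would acylate the ortho carbon to give flavanone A6.
- In its favour: C2 comes from an enantiopure building block and needs no asymmetric catalysis, which is more secure in principle than step 10; the aryl ether is symmetrical, so the acylation has only one outcome, equal to the regiochemical certainty of step 8; the sequence is short.
- Against it here: the benzylic C–O bond of A7 can ionise or undergo β-elimination of the aryloxy group under the acidic acylation, which would erode C2. A6 still has hydrogen at C8, so the methine and ring D must be attached afterwards, on methylated oxygens, in the presence of a C2 centre that tolerates neither base nor strong acid. Any late union at C8 (conjugate addition to an alkylidene trione) would form the methine without control because C2 is remote.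
- Comparison: on step count to the flavanone core and on the origin of C2 it is the better plan. On mechanism it is simpler. On structure it postpones the hardest stereocentre to the point where the molecule is most fragile, whereas the chosen plan fixes that centre in step 1 and creates C2 last.

Key step: step 4

Assumption: quinidine is taken to open 1 to the (3S)-hemiester 2; if the sense proves opposite, its pseudoenantiomer quinine is used instead.

Assumption: the (R,R)-diene ligand of step 10 is taken to deliver phenyl to the face of C2 that gives 2R; if not, the (S,S)-ligand is used.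

Remark: atom mapping of 6 and 12 confirms the regiochemistry (C8a–OH free, hydrogen at C4a, ethers at C5 and C7) and the 3R descriptor of both, so no structure needed correction. The same carbon is S from 17 onwards only because ring D outranks ring A.

## Route

Step 1
Reactants: 1 3-isobutylglutaric anhydride
Product: 2 (3S)-3-(2-methoxy-2-oxoethyl)-5-methylhexanoic acid
Conditions: MeOH (3 equiv), quinidine (1.1 equiv, recovered by acid extraction), PhMe, −55 °C
Reagents that add atoms: methanol, CO
Why: Alkaloid-mediated desymmetrisation of a prochiral cyclic anhydride: the quinuclidine nitrogen delivers methanol as a general base to one of the two enantiotopic carbonyl groups, which sets the centre that becomes the C8 methine. The low temperature suppresses the uncatalysed background reaction, and the enantiomeric purity can be raised by crystallising an amine salt of 2.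

Step 2
Reactants: 2 (3S)-3-(2-methoxy-2-oxoethyl)-5-methylhexanoic acid
Product: 3 methyl (3R)-3-(2-chloro-2-oxoethyl)-5-methylhexanoate
Conditions: (COCl)2 (1.2 equiv), DMF (cat.), CH2Cl2, 0 °C to rt; concentrated below 25 °C and used crude
Reagents that add atoms: oxalyl chloride, O=C(Cl)C(=O)Cl
Why: Standard Vilsmeier-type conversion of an acid into its chloride; the stereocentre is β to both carbonyl groups and cannot enolise (the descriptor changes by priority only). Keeping the crude chloride cold and using it at once guards against the intramolecular ester–acid chloride interchange that would swap the two arms and erode the enantiomeric purity.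

Step 3
Reactants: 3 methyl (3R)-3-(2-chloro-2-oxoethyl)-5-methylhexanoate; 4 1-ethoxyprop-1-yne
Product: 6 methyl (3R)-3-(2-ethoxy-3-methyl-4-oxocyclobut-2-en-1-yl)-5-methylhexanoate (both configurations at the ring carbon), via aldoketene 5 (not isolated)
Conditions: 3 added over 4 h to 4 (2 equiv) and Et3N (1.3 equiv), CH2Cl2, rt
Reagents that add atoms: none
Why: Dehydrochlorination gives aldoketene 5, which undergoes the thermal [2+2] cycloaddition of ketenes with ynol ethers: the nucleophilic methyl-bearing carbon of 4 bonds to the ketene carbonyl carbon and the ethoxy-bearing carbon to the ketene α-carbon, so the 3-ethoxy-2-methyl-4-alkyl cyclobutenone is the only regioisomer expected. Slow addition into an excess of 4 keeps the ketene dilute enough to outrun its dimerisation; the new ring centre forms without control, which is harmless because it becomes aromatic C8.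

Step 4
Reactants: 6 methyl (3R)-3-(2-ethoxy-3-methyl-4-oxocyclobut-2-en-1-yl)-5-methylhexanoate; 7 ethoxyacetylene
Product: 12 methyl (3R)-3-(2,4-diethoxy-6-hydroxy-3-methylphenyl)-5-methylhexanoate, via vinylketene 8 (not isolated), via vinylcyclobutenone 9 (not isolated), via dienylketene 10 (not isolated), via cyclohexadienone 11 (not isolated)
Conditions: 7 (3 equiv), degassed PhMe, hν (300 nm, Pyrex), rt; then 80 °C, sealed vessel
Reagents that add atoms: none
Why: Proposed new method: irradiation opens 6 by 4π-electrocyclic cleavage of the C(=O)–CH bond to vinylketene 8 with the alkyl-bearing carbon rotating outwards; the unsubstituted, nucleophilic carbon of 7 then attacks the ketene carbon and the ethoxy-bearing carbon bonds to the methyl-bearing carbon in a [2+2] cycloaddition, which forms C4a–C8a and C5–C6 and gives 9. Cyclobutenone 9 opens again to dienylketene 10, which closes ring A by a thermal disrotatory 6π-electrocyclisation that re-forms C8–C8a, and dienone 11 tautomerises to phenol 12. The closest known reaction is the Danheiser benzannulation of 3-alkyl- or 3-arylcyclobutenones with alkoxyacetylenes, which gives resorcinol monoethers; what is untested is the 3-ethoxy group of 6, a donor that stabilises the four-membered vinylogous ester and should raise the barrier of the first opening, which is why that opening is triggered by light at room temperature and not by heating 7 to the point where it loses ethylene. No stereocentre is created: the ring centre of 6 becomes sp2 and the side-chain centre is never enolisable. The step needs regiocontrol in the [2+2] event, secured by the polarity of the ynol ether (hydrogen ends at C4a, ethoxy at C5), and it needs the side-chain C–H to stay out of 1,5-hydrogen shifts, secured by the outward rotation that places the stereocentre trans to the ketene. The ketene oxygen ends as the only free phenol (C8a–OH) while C5 and C7 are ethers, the differentiation on which the rest of the route relies, and the excess of 7 favours capture of 8 over its reclosure or dimerisation.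

Step 5
Reactants: 12 methyl (3R)-3-(2,4-diethoxy-6-hydroxy-3-methylphenyl)-5-methylhexanoate
Product: 13 (4R)-5,7-diethoxy-6-methyl-4-(2-methylpropyl)-3,4-dihydro-2H-chromen-2-one
Conditions: TsOH·H2O (10 mol%), PhMe, reflux through 4 Å molecular sieves
Reagents that add atoms: none
Why: Acid-catalysed intramolecular transesterification closes the six-membered aryl lactone on C8a–OH, the only phenol of 12, and removal of methanol drives it. The lactone masks this phenol and turns the carbonyl group into an aryl ester, an activated acyl donor for step 7.

Step 6
Reactants: 14 2,2,4,4-tetramethylcyclobutane-1,3-dione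
Product: 15 methyl 2,2,4-trimethyl-3-oxopentanoate
Conditions: NaOMe (5 mol%), MeOH, reflux
Reagents that add atoms: methanol, CO
Why: Methoxide adds to one carbonyl group of the strained, non-enolisable dione and the four-membered ring opens by retro-Claisen cleavage; protonation by methanol gives the β-keto ester and returns the catalyst.

Step 7
Reactants: 13 (4R)-5,7-diethoxy-6-methyl-4-(2-methylpropyl)-3,4-dihydro-2H-chromen-2-one; 15 methyl 2,2,4-trimethyl-3-oxopentanoate
Product: 17 2-[(1S)-1-(2,4-diethoxy-6-hydroxy-3-methylphenyl)-3-methylbutyl]-3-hydroxy-4,4,6,6-tetramethylcyclohex-2-ene-1,5-dione, via triketo ester 16 (not isolated)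
Conditions: 15 (2.5 equiv), LiN(i-Pr)2 (2.5 equiv), THF, −78 °C; then 13, −78 to 50 °C; aq. HCl
Reagents that add atoms: none
Why: Crossed Claisen acylation followed by Dieckmann condensation: the only enolate 15 can form attacks the aryl ester carbonyl of 13 and releases the C8a phenoxide to give 16 (if 13 is enolised instead, its enolate can expel the phenoxide to a ketene, which the same nucleophile acylates to the same product). The second equivalent of enolate deprotonates the CH2 next to the new ketone, and that enolate closes ring D 6-exo-trig on the methyl ester. Formation of the stabilised ring D enolate drives the sequence, and the methine is never deprotonated because it lies β to every carbonyl group.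

Step 8
Reactants: 17 2-[(1S)-1-(2,4-diethoxy-6-hydroxy-3-methylphenyl)-3-methylbutyl]-3-hydroxy-4,4,6,6-tetramethylcyclohex-2-ene-1,5-dione
Product: 18 2-[(1S)-1-(3-acetyl-4,6-diethoxy-2-hydroxy-5-methylphenyl)-3-methylbutyl]-3-hydroxy-4,4,6,6-tetramethylcyclohex-2-ene-1,5-dione
Conditions: AcCl (2.5 equiv), TiCl4 (3.5 equiv), CH2Cl2, −20 to 0 °C; cold aq. HCl
Reagents that add atoms: acetyl chloride, CC(=O)Cl
Why: Friedel–Crafts acylation at C4a, the only unsubstituted carbon of ring A, activated by the ortho C8a–OH, the ortho C5 ether and the para C7 ether; the titanium phenoxide delivers the acyl group ortho, and any enol or phenol acetate formed on the way is expected to hydrolyse in the work-up. The low temperature is meant to spare the C5 ether next to the new ketone, whose survival keeps C8a–OH the only phenol able to close ring C.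

Step 9
Reactants: 18 2-[(1S)-1-(3-acetyl-4,6-diethoxy-2-hydroxy-5-methylphenyl)-3-methylbutyl]-3-hydroxy-4,4,6,6-tetramethylcyclohex-2-ene-1,5-dione
Product: 20 2-[(1S)-1-(5,7-diethoxy-6-methyl-4-oxo-4H-chromen-8-yl)-3-methylbutyl]-3-hydroxy-4,4,6,6-tetramethylcyclohex-2-ene-1,5-dione, via ketoaldehyde 19 (not isolated)
Conditions: HCO2Et (10 equiv), NaH (5 equiv), THF, 0 °C to rt; then HCl, EtOH, 50 °C
Reagents that add atoms: ethyl formate, CCOC=O
Why: Claisen formylation of the methyl ketone (as the trianion of 18) gives ketoaldehyde 19, whose hemiacetal with C8a–OH loses water under acid to give the chromone; because C5 is still an ether, C8a–OH is the only oxygen that can become O1. Ring C is made flat on purpose so that C2 can be set afterwards by a catalyst.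

Step 10
Reactants: 20 2-[(1S)-1-(5,7-diethoxy-6-methyl-4-oxo-4H-chromen-8-yl)-3-methylbutyl]-3-hydroxy-4,4,6,6-tetramethylcyclohex-2-ene-1,5-dione; 21 phenylboronic acid
Product: 22 2-[(1S)-1-[(2R)-5,7-diethoxy-6-methyl-4-oxo-2-phenyl-3,4-dihydro-2H-chromen-8-yl]-3-methylbutyl]-3-hydroxy-4,4,6,6-tetramethylcyclohex-2-ene-1,5-dione
Conditions: 21 (3 equiv), [RhCl(C2H4)2]2 (3 mol%), (R,R)-2,5-diphenylbicyclo[2.2.2]octa-2,5-diene (6.6 mol%), KOH (1.5 equiv), dioxane/H2O 10:1, 40 °C; dilute HCl work-up
Reagents that add atoms: none
Why: Hayashi–Miyaura asymmetric 1,4-addition: a phenyl complex of monovalent rhodium bound to the chiral diene adds across C2=C3 of the chromone and the rhodium enolate is protonated, so the ligand decides the face and sets C2 as R; the methine five bonds away should not interfere. KOH converts ring D into its potassium enolate and the excess of 21 buffers the remaining base, which protects the product against ring opening. Diketonate complexes of monovalent rhodium are themselves competent precatalysts for this reaction, so ring D is not expected to poison it.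

Step 11
Reactants: 22 2-[(1S)-1-[(2R)-5,7-diethoxy-6-methyl-4-oxo-2-phenyl-3,4-dihydro-2H-chromen-8-yl]-3-methylbutyl]-3-hydroxy-4,4,6,6-tetramethylcyclohex-2-ene-1,5-dione
Product: 23 2-[(1S)-1-[(2R)-5,7-dihydroxy-6-methyl-4-oxo-2-phenyl-3,4-dihydro-2H-chromen-8-yl]-3-methylbutyl]-3-hydroxy-4,4,6,6-tetramethylcyclohex-2-ene-1,5-dione
Conditions: BCl3 (6 equiv), n-Bu4NI (6 equiv), CH2Cl2, −78 to 0 °C; pH 5 buffer work-up
Reagents that add atoms: none
Why: Lewis acid-assisted SN2 dealkylation: BCl3 activates the C5 ether by chelation with the C4 ketone and the C7 ether because its two ortho neighbours twist it out of conjugation and make it basic, and iodide removes each ethyl group as iodoethane at low temperature. Cold aprotic conditions avoid enolisation at C3 and ionisation of O1–C2, so both stereocentres should survive, and they avoid condensation of the new C7–OH with ring D.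

## Compound list

1 | 3-isobutylglutaric anhydride, 4-(2-methylpropyl)oxane-2,6-dione | CC(C)CC1CC(=O)OC(=O)C1 | starting material
2 | (3S)-3-(2-methoxy-2-oxoethyl)-5-methylhexanoic acid | OC(=O)C[C@H](CC(C)C)CC(=O)OC | intermediate
3 | methyl (3R)-3-(2-chloro-2-oxoethyl)-5-methylhexanoate | ClC(=O)C[C@H](CC(C)C)CC(=O)OC | intermediate
4 | 1-ethoxyprop-1-yne | CCOC#CC | starting material
5 | methyl (3R)-5-methyl-3-(2-oxoethenyl)hexanoate (aldoketene) | O=C=C[C@H](CC(C)C)CC(=O)OC | intermediate
6 | methyl (3R)-3-(2-ethoxy-3-methyl-4-oxocyclobut-2-en-1-yl)-5-methylhexanoate, both configurations at the ring carbon | CCOC1=C(C)C(=O)C1[C@H](CC(C)C)CC(=O)OC | intermediate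
7 | ethoxyacetylene (ethoxyethyne) | CCOC#C | starting material
8 | methyl (3R,4Z)-5-ethoxy-6-methyl-3-(2-methylpropyl)-7-oxohepta-4,6-dienoate (vinylketene) | O=C=C(C)/C(OCC)=C/[C@H](CC(C)C)CC(=O)OC | intermediate
9 | methyl (3R,4Z)-5-ethoxy-5-(2-ethoxy-1-methyl-4-oxocyclobut-2-en-1-yl)-3-(2-methylpropyl)pent-4-enoate, both configurations at the ring carbon | O=C1C=C(OCC)C1(C)/C(OCC)=C/[C@H](CC(C)C)CC(=O)OC | intermediate
10 | methyl (3R,4Z,6E)-5,7-diethoxy-6-methyl-3-(2-methylpropyl)-9-oxonona-4,6,8-trienoate (dienylketene) | O=C=C/C(OCC)=C(C)\C(OCC)=C\[C@H](CC(C)C)CC(=O)OC | intermediate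
11 | methyl (3R)-3-(2,4-diethoxy-3-methyl-6-oxocyclohexa-2,4-dien-1-yl)-5-methylhexanoate, both configurations at the ring carbon | O=C1C=C(OCC)C(C)=C(OCC)C1[C@H](CC(C)C)CC(=O)OC | intermediate
12 | methyl (3R)-3-(2,4-diethoxy-6-hydroxy-3-methylphenyl)-5-methylhexanoate | CCOc1cc(O)c([C@H](CC(C)C)CC(=O)OC)c(OCC)c1C | intermediate
13 | (4R)-5,7-diethoxy-6-methyl-4-(2-methylpropyl)-3,4-dihydro-2H-chromen-2-one | CCOc1cc2OC(=O)C[C@@H](CC(C)C)c2c(OCC)c1C | intermediate
14 | 2,2,4,4-tetramethylcyclobutane-1,3-dione | CC1(C)C(=O)C(C)(C)C1=O | starting material
15 | methyl 2,2,4-trimethyl-3-oxopentanoate | COC(=O)C(C)(C)C(=O)C(C)C | intermediate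
16 | methyl (7R)-7-(2,4-diethoxy-6-hydroxy-3-methylphenyl)-2,2,4,4,9-pentamethyl-3,5-dioxodecanoate | CCOc1cc(O)c([C@H](CC(C)C)CC(=O)C(C)(C)C(=O)C(C)(C)C(=O)OC)c(OCC)c1C | intermediate
17 | 2-[(1S)-1-(2,4-diethoxy-6-hydroxy-3-methylphenyl)-3-methylbutyl]-3-hydroxy-4,4,6,6-tetramethylcyclohex-2-ene-1,5-dione | CCOc1cc(O)c([C@H](CC(C)C)C2=C(O)C(C)(C)C(=O)C(C)(C)C2=O)c(OCC)c1C | intermediate
18 | 2-[(1S)-1-(3-acetyl-4,6-diethoxy-2-hydroxy-5-methylphenyl)-3-methylbutyl]-3-hydroxy-4,4,6,6-tetramethylcyclohex-2-ene-1,5-dione | CCOc1c(C)c(OCC)c([C@H](CC(C)C)C2=C(O)C(C)(C)C(=O)C(C)(C)C2=O)c(O)c1C(C)=O | intermediate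
19 | 2-[(1S)-1-[4,6-diethoxy-2-hydroxy-5-methyl-3-(3-oxopropanoyl)phenyl]-3-methylbutyl]-3-hydroxy-4,4,6,6-tetramethylcyclohex-2-ene-1,5-dione | CCOc1c(C)c(OCC)c([C@H](CC(C)C)C2=C(O)C(C)(C)C(=O)C(C)(C)C2=O)c(O)c1C(=O)CC=O | intermediate
20 | 2-[(1S)-1-(5,7-diethoxy-6-methyl-4-oxo-4H-chromen-8-yl)-3-methylbutyl]-3-hydroxy-4,4,6,6-tetramethylcyclohex-2-ene-1,5-dione | CCOc1c(C)c(OCC)c([C@H](CC(C)C)C2=C(O)C(C)(C)C(=O)C(C)(C)C2=O)c2occc(=O)c12 | intermediate
21 | phenylboronic acid | OB(O)c1ccccc1 | starting material
22 | 2-[(1S)-1-[(2R)-5,7-diethoxy-6-methyl-4-oxo-2-phenyl-3,4-dihydro-2H-chromen-8-yl]-3-methylbutyl]-3-hydroxy-4,4,6,6-tetramethylcyclohex-2-ene-1,5-dione | Cc1c(OCC)c2c(c([C@H](CC(C)C)C3=C(O)C(C)(C)C(=O)C(C)(C)C3=O)c1OCC)O[C@@H](c1ccccc1)CC2=O | intermediate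
23 | 2-[(1S)-1-[(2R)-5,7-dihydroxy-6-methyl-4-oxo-2-phenyl-3,4-dihydro-2H-chromen-8-yl]-3-methylbutyl]-3-hydroxy-4,4,6,6-tetramethylcyclohex-2-ene-1,5-dione (CNP0249552.1) | Cc1c(O)c2c(c([C@H](CC(C)C)C3=C(O)C(C)(C)C(=O)C(C)(C)C3=O)c1O)O[C@@H](c1ccccc1)CC2=O | target

## Step count and least certain steps

Total: 11 steps. Longest linear sequence: 10 steps (steps 1 to 5 and 7 to 11); step 6 is a one-step side branch. The chromone detour (steps 8 to 10) costs one step more than a cinnamoylation and oxa-Michael closure would, in exchange for a C–C bond-forming asymmetric step that is not equilibrium-limited.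

**Step 4 (key step, proposed new method).** What may go wrong:
- the donor-stabilised cyclobutenone may be reluctant to open, so that the vinylketene never reaches a useful concentration;
- 7 loses ethylene if heat has to replace light;
- reclosure or dimerisation of the vinylketene may win over its capture;
- inward rotation followed by a 1,5-hydrogen shift would destroy the stereocentre;
- ketene fragments may acylate the product phenol.

Fallback (known chemistry only): ring A is bought as an arene and the methine is set by asymmetric conjugate addition. This fallback cannot branch from an intermediate, because it no longer grows the ring from 2. It sets out from commercial 2-methylbenzene-1,3-diol F1 and comes back to the route at 13, replacing steps 1 to 5. F1 is O-ethylated (EtI, K2CO3, DMF) to 1,3-diethoxy-2-methylbenzene F2. C–H borylation at the only ring position without an ortho neighbour ([Ir(OMe)(cod)]2, 4,4'-di-tert-butyl-2,2'-bipyridine, B2pin2) gives aryl boronate F3, which is oxidised in the same flask (aqueous Oxone) to 3,5-diethoxy-4-methylphenol F4. Hydroarylation and lactonisation with ethyl propiolate (Pd(OAc)2, CF3CO2H, CH2Cl2) give 5,7-diethoxy-6-methylcoumarin F5; the two ortho positions of F4 are equivalent. Copper-catalysed asymmetric conjugate addition of i-BuMgBr (CuBr·SMe2, a chiral ferrocenyl diphosphine of the Josiphos family, t-BuOMe, −72 °C) then gives 13, the ligand enantiomer being chosen for the 4R lactone.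

**Step 7.** What may go wrong: proton transfer from 13 to the hindered enolate may outrun C–C bond formation, and the methoxide released by the ring closure may cleave the non-enolisable 1,3-dicarbonyl units of 16 by retro-Claisen reaction. Fallback: the polarity is reversed; it sets out from 13 (with 14) and comes back at 17. The enolate of 13 (LiN(SiMe3)2, THF, −78 °C) is added to 14, a strained ketone that cannot be enolised. The aldolate should fragment by opening of the four-membered ring to the 3-acyl lactone (4R)-5,7-diethoxy-6-methyl-4-(2-methylpropyl)-3-(2,2,4-trimethyl-3-oxopentanoyl)-3,4-dihydro-2H-chromen-2-one F6. A second treatment with LiN(SiMe3)2 (2.2 equiv, THF, 0 to 60 °C) enolises the isopropyl ketone, which acylates on the aryl ester carbonyl and releases the C8a phenoxide to give 17.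

**Step 10.** What may go wrong: chelation of the ring D enolate may inhibit the catalyst; addition to the electron-rich, fully substituted chromone may be sluggish; base-induced opening and reclosure of ring C would erode C2. Fallback: C2 is formed without control and the epimers are separated; it sets out from 18 and comes back at 22. Claisen–Schmidt condensation of 18 with benzaldehyde (KOH, EtOH) gives the 2'-hydroxychalcone F7. Cyclisation (NaOAc, EtOH, reflux) gives 22 together with its (2S)-epimer F8; the two are diastereomers because the methine is fixed, and are separated by chromatography. F8 is re-equilibrated through F7 under the same conditions and recycled.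

**Step 11.** What may go wrong: Lewis acid-induced opening of ring C with loss of C2 integrity, incomplete cleavage of the hindered C7 ether, condensation of C7–OH with ring D, and dealkylation at C8. Fallback: the ethers are exchanged before any sensitive centre but the methine exists; it sets out from 13 and comes back at 23. Lactone 13 is de-ethylated (BBr3, CH2Cl2, −78 to 0 °C; the lactone recloses on work-up) to (4R)-5,7-dihydroxy-6-methyl-4-(2-methylpropyl)-3,4-dihydro-2H-chromen-2-one F9 and benzylated (BnBr, K2CO3, acetone) to the dibenzyl ether F10. Steps 7 to 10 are then run on the benzyl series, with AcOH/(CF3CO)2O in place of AcCl/TiCl4 in the acetylation to spare the benzyl ethers. This gives in turn the ring D phenol F11, the acetophenone F12, the chromone F13 and the (2R)-flavanone F14. Hydrogenolysis (H2, Pd/C, EtOAc, rt) of F14 gives 23 under neutral conditions.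

## Further compounds

F1 | step 4 | 2-methylbenzene-1,3-diol | Cc1c(O)cccc1O
F2 | step 4 | 1,3-diethoxy-2-methylbenzene | CCOc1cccc(OCC)c1C
F3 | step 4 | 2-(3,5-diethoxy-4-methylphenyl)-4,4,5,5-tetramethyl-1,3,2-dioxaborolane | CCOc1cc(B2OC(C)(C)C(C)(C)O2)cc(OCC)c1C
F4 | step 4 | 3,5-diethoxy-4-methylphenol | CCOc1cc(O)cc(OCC)c1C
F5 | step 4 | 5,7-diethoxy-6-methyl-2H-chromen-2-one | CCOc1cc2OC(=O)C=Cc2c(OCC)c1C
F6 | step 7 | (4R)-5,7-diethoxy-6-methyl-4-(2-methylpropyl)-3-(2,2,4-trimethyl-3-oxopentanoyl)-3,4-dihydro-2H-chromen-2-one, both configurations at C3 | CCOc1cc2OC(=O)C(C(=O)C(C)(C)C(=O)C(C)C)[C@@H](CC(C)C)c2c(OCC)c1C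
F7 | step 10 | 2-[(1S)-1-{4,6-diethoxy-2-hydroxy-5-methyl-3-[(2E)-3-phenylprop-2-enoyl]phenyl}-3-methylbutyl]-3-hydroxy-4,4,6,6-tetramethylcyclohex-2-ene-1,5-dione | CCOc1c(C)c(OCC)c([C@H](CC(C)C)C2=C(O)C(C)(C)C(=O)C(C)(C)C2=O)c(O)c1C(=O)/C=C/c1ccccc1
F8 | step 10 | 2-[(1S)-1-[(2S)-5,7-diethoxy-6-methyl-4-oxo-2-phenyl-3,4-dihydro-2H-chromen-8-yl]-3-methylbutyl]-3-hydroxy-4,4,6,6-tetramethylcyclohex-2-ene-1,5-dione | Cc1c(OCC)c2c(c([C@H](CC(C)C)C3=C(O)C(C)(C)C(=O)C(C)(C)C3=O)c1OCC)O[C@H](c1ccccc1)CC2=O
F9 | step 11 | (4R)-5,7-dihydroxy-6-methyl-4-(2-methylpropyl)-3,4-dihydro-2H-chromen-2-one | Oc1cc2OC(=O)C[C@@H](CC(C)C)c2c(O)c1C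
F10 | step 11 | (4R)-5,7-bis(benzyloxy)-6-methyl-4-(2-methylpropyl)-3,4-dihydro-2H-chromen-2-one | C(c1ccccc1)Oc1cc2OC(=O)C[C@@H](CC(C)C)c2c(OCc2ccccc2)c1C
F11 | step 11 | 2-[(1S)-1-[2,4-bis(benzyloxy)-6-hydroxy-3-methylphenyl]-3-methylbutyl]-3-hydroxy-4,4,6,6-tetramethylcyclohex-2-ene-1,5-dione | C(c1ccccc1)Oc1cc(O)c([C@H](CC(C)C)C2=C(O)C(C)(C)C(=O)C(C)(C)C2=O)c(OCc2ccccc2)c1C
F12 | step 11 | 2-[(1S)-1-[3-acetyl-4,6-bis(benzyloxy)-2-hydroxy-5-methylphenyl]-3-methylbutyl]-3-hydroxy-4,4,6,6-tetramethylcyclohex-2-ene-1,5-dione | C(c1ccccc1)Oc1c(C)c(OCc2ccccc2)c([C@H](CC(C)C)C2=C(O)C(C)(C)C(=O)C(C)(C)C2=O)c(O)c1C(C)=O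
F13 | step 11 | 2-[(1S)-1-[5,7-bis(benzyloxy)-6-methyl-4-oxo-4H-chromen-8-yl]-3-methylbutyl]-3-hydroxy-4,4,6,6-tetramethylcyclohex-2-ene-1,5-dione | C(c1ccccc1)Oc1c(C)c(OCc2ccccc2)c([C@H](CC(C)C)C2=C(O)C(C)(C)C(=O)C(C)(C)C2=O)c2occc(=O)c12
F14 | step 11 | 2-[(1S)-1-[(2R)-5,7-bis(benzyloxy)-6-methyl-4-oxo-2-phenyl-3,4-dihydro-2H-chromen-8-yl]-3-methylbutyl]-3-hydroxy-4,4,6,6-tetramethylcyclohex-2-ene-1,5-dione | Cc1c(OCc2ccccc2)c2c(c([C@H](CC(C)C)C3=C(O)C(C)(C)C(=O)C(C)(C)C3=O)c1OCc1ccccc1)O[C@@H](c1ccccc1)CC2=O
A1 | alternative 1 | 2-[(1S)-1-(5,7-dimethoxy-6-methyl-4-oxo-2-phenyl-4H-chromen-8-yl)-3-methylbutyl]-3-hydroxy-4,4,6,6-tetramethylcyclohex-2-ene-1,5-dione | COc1c(C)c(OC)c([C@H](CC(C)C)C2=C(O)C(C)(C)C(=O)C(C)(C)C2=O)c2oc(-c3ccccc3)cc(=O)c12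
A2 | alternative 1 | 7-hydroxy-5-methoxy-6-methyl-8-[(1R)-3-methyl-1-(2,4,6-trihydroxyphenyl)butyl]-2-phenyl-4H-chromen-4-one | COc1c(C)c(O)c([C@H](CC(C)C)c2c(O)cc(O)cc2O)c2oc(-c3ccccc3)cc(=O)c12
A3 | alternative 2 | 5,7-dimethoxy-6-methyl-2-phenyl-4H-chromen-4-one | COc1cc2oc(-c3ccccc3)cc(=O)c2c(OC)c1C
A4 | alternative 2 | 3,5-dimethoxy-4-methyl-2-(trimethylsilyl)phenyl trifluoromethanesulfonate | COc1cc(OS(=O)(=O)C(F)(F)F)c([Si](C)(C)C)c(OC)c1C
A5 | alternative 2 | 3-phenylprop-2-ynoic acid | OC(=O)C#Cc1ccccc1
A6 | alternative 3 | (2R)-5,7-dimethoxy-6-methyl-2-phenyl-2,3-dihydro-4H-chromen-4-one | COc1cc2O[C@@H](c3ccccc3)CC(=O)c2c(OC)c1C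
A7 | alternative 3 | (3R)-3-(3,5-dimethoxy-4-methylphenoxy)-3-phenylpropanoic acid | COc1cc(O[C@@H](c2ccccc2)CC(=O)O)cc(OC)c1C
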